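**Retrosynthetic overview**

1. The target is the enol ether obtained by dehydrating a 10‑alkoxy‑11‑hydroxy‑10,11‑dihydrodibenzo[b,f]oxepine and removing two O‑allyl groups (C‑10 = oxygen‑bearing carbon next to ring B, C‑11 = carbon next to the prenylated ring A).
2. That hydroxy oxane comes from a five‑membered cyclic hemiketal (oxolan‑2‑ol at C‑11) by one‑carbon ring enlargement with a tethered benzylic sulfonium ylide on ring B, which forms C‑10–C‑11 (oxepine) and O–C‑10 (oxane) in one operation.
3. The hemiketal comes from the aryllithium of a bromo diaryl ether and a tricyclic γ‑lactone; the lactone comes from a copper‑catalysed [2+2] photocycloaddition of the prenyl ether of (R)‑1‑methylcyclopent‑2‑enol (RCM of (R)‑linalool), followed by RuO4 oxidation.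
4. Enabling feature: on the cis‑bicyclo[3.2.0]heptane the tertiary oxygen on the methyl‑bearing carbon and the cyclobutane CH that carries the aryl carbon both sit on the concave face, 1,3 across the ring‑fusion CH. They therefore close a five‑membered hemiketal and, after carbon insertion, hold the alkoxide next to C‑10, while the diaryl‑ether oxygen tethers the ring B benzylic carbon to the ring A ketone.
5. Ring order: cyclopentane (RCM) → cyclobutane + oxolane ([2+2]) → diaryl ether (SNAr, separate branch) → oxepine + oxane (oxolane enlarged to oxane) → enol ether double bond.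

Key step: step 14

Assumption: (R)‑(−)‑linalool of high enantiomeric purity is taken as the commercial source of the only independent stereocentre (the methyl‑bearing C–O carbon, R in the target); the other three stereocentres follow from the forced cis ring fusions.

**Route**

Step 1
Reactants: 1 (R)‑linalool
Product: 2 (R)‑1‑methylcyclopent‑2‑en‑1‑ol
Conditions: second‑generation Grubbs catalyst (H2IMes)(PCy3)Cl2Ru=CHPh (0.5 mol %), CH2Cl2, rt
Reagents that add atoms: none
Why: Ring‑closing metathesis of the 1,6‑diene, driven by loss of isobutene and accelerated by the allylic hydroxyl, should close the cyclopentene without touching the quaternary stereocentre.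

Step 2
Reactants: 2 (R)‑1‑methylcyclopent‑2‑en‑1‑ol; 3 prenyl bromide
Product: 4 (R)‑1‑methyl‑1‑[(3‑methylbut‑2‑en‑1‑yl)oxy]cyclopent‑2‑ene
Conditions: NaH, THF/DMF, 0 °C to rt
Reagents that add atoms: none
Why: Williamson etherification of the tertiary sodium alkoxide at the unhindered primary allylic carbon (SN2) should give the ether with no stereocentre formed or affected.

Step 3
Reactants: 4 prenyl ether
Product: 5 tricyclic ether (1R,2R,5S,7R)‑2,6,6‑trimethyl‑2,7‑(epoxymethano)bicyclo[3.2.0]heptane
Conditions: (CuOTf)2·C6H6 (5 mol %), Et2O, hν 254 nm (quartz), rt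
Reagents that add atoms: none
Why: Copper‑triflate‑catalysed intramolecular [2+2] photocycloaddition of a diallyl‑type ether (Salomon–Kochi reaction): the three‑atom O–CH2 tether forces the cyclobutane onto the oxygen‑bearing face of the cyclopentene with cis fusion of all rings, so the three new stereocentres follow from the linalool carbon.

Step 4
Reactants: 5 tricyclic ether
Product: 6 tricyclic γ‑lactone (1R,2R,5S,7R)‑2‑hydroxy‑2,6,6‑trimethylbicyclo[3.2.0]heptane‑7‑carboxylic acid lactone
Conditions: RuCl3·xH2O (cat.), NaIO4, MeCN/EtOAc/H2O, rt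
Reagents that add atoms: sodium periodate [Na+].[O-]I(=O)(=O)=O
Why: RuO4 generated in the flask oxidises the only ether CH2 to the lactone carbonyl (the other α‑carbon is quaternary), leaving C–C bonds and stereocentres untouched.

Step 5
Reactants: 7 2‑fluoro‑4‑hydroxybenzaldehyde
Product: 8 4‑(allyloxy)‑2‑fluorobenzaldehyde
Conditions: allyl bromide, K2CO3, DMF, rt
Reagents that add atoms: allyl bromide C=CCBr
Why: Williamson O‑allylation installs a phenol protecting group that survives aryllithium, methyl triflate and base and is removed later under neutral palladium catalysis.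

Step 6
Reactants: 8 4‑(allyloxy)‑2‑fluorobenzaldehyde; 9 resorcinol
Product: 10 4‑(allyloxy)‑2‑(3‑hydroxyphenoxy)benzaldehyde
Conditions: resorcinol (3 equiv), K2CO3, DMF, 100 °C
Reagents that add atoms: none
Why: Nucleophilic aromatic substitution of the fluoride activated by the ortho formyl group, with excess resorcinol to hold the reaction at mono‑arylation.

Step 7
Reactants: 10 4‑(allyloxy)‑2‑(3‑hydroxyphenoxy)benzaldehyde
Product: 11 4‑(allyloxy)‑2‑(2‑bromo‑5‑hydroxyphenoxy)benzaldehyde
Conditions: NBS, MeCN, −20 °C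
Reagents that add atoms: N‑bromosuccinimide O=C1CCC(=O)N1Br
Why: Electrophilic bromination should go para to the free hydroxyl (ortho to the aryloxy oxygen) on the more electron‑rich, aldehyde‑free ring.

Step 8
Reactants: 11 bromophenol; 3 prenyl bromide
Product: 12 4‑(allyloxy)‑2‑[2‑bromo‑5‑hydroxy‑4‑(3‑methylbut‑2‑en‑1‑yl)phenoxy]benzaldehyde
Conditions: NaH, toluene, 0 °C; then prenyl bromide, rt
Reagents that add atoms: none
Why: Ortho C‑alkylation of the sodium phenoxide as a tight ion pair in a non‑polar solvent, the ortho position between the two oxygens being sterically blocked.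

Step 9
Reactants: 12 prenylated bromophenol
Product: 13 4‑(allyloxy)‑2‑[5‑(allyloxy)‑2‑bromo‑4‑(3‑methylbut‑2‑en‑1‑yl)phenoxy]benzaldehyde
Conditions: allyl bromide, K2CO3, DMF, 50 °C
Reagents that add atoms: allyl bromide C=CCBr
Why: Williamson O‑allylation protects the second phenol with the same group as the first.

Step 10
Reactants: 13 bis‑allyl aldehyde
Product: 14 {4‑(allyloxy)‑2‑[5‑(allyloxy)‑2‑bromo‑4‑(3‑methylbut‑2‑en‑1‑yl)phenoxy]phenyl}methanol
Conditions: NaBH4, MeOH/THF, 0 °C
Reagents that add atoms: none
Why: Borohydride reduces the aryl aldehyde while the aryl bromide and olefins are inert.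

Step 11
Reactants: 14 benzylic alcohol
Product: 15 1‑(allyloxy)‑5‑{5‑(allyloxy)‑2‑[(methylsulfanyl)methyl]phenoxy}‑4‑bromo‑2‑(3‑methylbut‑2‑en‑1‑yl)benzene
Conditions: MeSSMe, Bu3P, THF, rt
Reagents that add atoms: dimethyl disulfide CSSC
Why: Hata reaction: the phosphonium formed from Bu3P and the disulfide activates the primary benzylic alcohol for displacement by methanethiolate under neutral conditions.

Step 12
Reactants: 15 bromo diaryl ether sulfide; 6 tricyclic γ‑lactone
Product: 17 cyclic hemiketal (2‑aryl‑oxolan‑2‑ol on the (1R,2R,5S,7R) core), via aryllithium 16 (not isolated)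
Conditions: t‑BuLi (2 equiv), THF, −78 °C; then 6, −78 to −40 °C; aq. NH4Cl
Reagents that add atoms: none
Why: Bromine–lithium exchange outruns any deprotonation at −78 °C and the aryllithium adds once to the lactone, the tetrahedral lithium hemiketal alkoxide not collapsing at low temperature; the hemiketal carbon forms as an anomeric mixture, which is of no consequence.

Step 13
Reactants: 17 cyclic hemiketal sulfide
Product: 18 benzyl(dimethyl)sulfonium triflate of the cyclic hemiketal
Conditions: MeOTf, 2,6‑di‑tert‑butylpyridine, CH2Cl2, −40 to 0 °C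
Reagents that add atoms: methyl trifluoromethanesulfonate COS(=O)(=O)C(F)(F)F
Why: S‑Methylation of the dialkyl sulfide, the softest and most nucleophilic site, while the hindered hemiketal hydroxyl, aryl ethers and olefins do not react; the salt is used cold and without purification.

Step 14
Reactants: 18 sulfonium triflate
Product: 20 ring‑enlarged hydroxy oxane (10‑alkoxy‑11‑hydroxy‑10,11‑dihydrodibenzo[b,f]oxepine, O‑10 and OH‑11 trans), via epoxide 19 (not isolated)
Conditions: KOt‑Bu (2.2 equiv), THF, −40 °C to rt
Reagents that add atoms: none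
Why: Proposed new method: base unmasks the ring‑opened keto alkoxide of the five‑membered hemiketal and turns the benzylic sulfonium into its ylide, whose carbon adds to the aryl ketone through the diaryl‑ether tether (7‑exo‑trig, closing the oxepine); the betaine collapses to the 10,11‑epoxide (3‑exo‑tet, loss of Me2S), and the tertiary alkoxide on the methyl‑bearing carbon then opens the epoxide at the benzylic CH of ring B (6‑endo‑tet, anti), so that the ylide carbon ends up between the ring oxygen and the former hemiketal carbon and the oxolane has become the oxane. The closest known reactions are the Corey–Chaykovsky epoxidation of ketones with benzylsulfonium ylides and the one‑carbon homologation of lactols by sulfur ylides followed by base‑mediated epoxy‑alcohol cyclisation. The two new stereocentres (C‑10 and C‑11) are trans through inversion in the epoxide opening but are not controlled relative to the core and need not be, since both become sp2 in step 15; the four core stereocentres are untouched because only the hemiketal C–O bond, never the C(Me)–O bond, is broken. The step needs attack at the distal epoxide carbon instead of 5‑exo attack: the proximal carbon is fully substituted and carries the bicyclic unit, whereas the distal carbon is a secondary benzylic centre activated by the para allyloxy group of ring B. It also needs carbonyl addition to outrun Sommelet–Hauser rearrangement of the ylide and epimerisation of the cyclobutane CH next to the ketone, which the intramolecular delivery and the hemiketal resting state (little free ketone) should secure.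

Step 15
Reactants: 20 hydroxy oxane
Product: 21 bis‑O‑allyl ether of the target
Conditions: Burgess reagent (MeO2CN−SO2N+Et3), toluene, 50 °C
Reagents that add atoms: none
Why: Burgess dehydration of the tertiary benzylic alcohol by syn elimination with the hydrogen on C‑10 (cis to the hydroxyl because the epoxide was opened anti) gives the tetrasubstituted enol ether conjugated with both rings under neutral conditions.

Step 16
Reactants: 21 bis‑O‑allyl ether
Product: 22 target CNP0185814.1
Conditions: Pd(PPh3)4 (5 mol %), morpholine, THF, rt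
Reagents that add atoms: none
Why: Palladium‑catalysed allyl transfer from both aryl allyl ethers to morpholine (Tsuji–Trost deallylation) frees the two phenols without touching the prenyl group or the enol ether.

**Compound list**

1 | (R)‑(−)‑linalool, (3R)‑3,7‑dimethylocta‑1,6‑dien‑3‑ol | C=C[C@](C)(O)CCC=C(C)C | starting material
2 | (R)‑1‑methylcyclopent‑2‑en‑1‑ol | C1=C[C@](C)(O)CC1 | intermediate
3 | prenyl bromide, 1‑bromo‑3‑methylbut‑2‑ene | CC(C)=CCBr | starting material
4 | (R)‑1‑methyl‑1‑[(3‑methylbut‑2‑en‑1‑yl)oxy]cyclopent‑2‑ene | C1=C[C@](C)(OCC=C(C)C)CC1 | intermediate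
5 | tricyclic ether, (1R,2R,5S,7R)‑2,6,6‑trimethyl‑2,7‑(epoxymethano)bicyclo[3.2.0]heptane, all ring fusions cis, O on C‑2 and CH2 on C‑7 both endo | C1[C@@H]2[C@H]3[C@H](CC[C@@]3(C)O1)C2(C)C | intermediate
6 | tricyclic γ‑lactone, (1R,2R,5S,7R)‑2‑hydroxy‑2,6,6‑trimethylbicyclo[3.2.0]heptane‑7‑carboxylic acid lactone | O=C1[C@@H]2[C@H]3[C@H](CC[C@@]3(C)O1)C2(C)C | intermediate
7 | 2‑fluoro‑4‑hydroxybenzaldehyde | O=Cc1ccc(O)cc1F | starting material
8 | 4‑(allyloxy)‑2‑fluorobenzaldehyde | O=Cc1ccc(OCC=C)cc1F | intermediate
9 | resorcinol | Oc1cccc(O)c1 | starting material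
10 | 4‑(allyloxy)‑2‑(3‑hydroxyphenoxy)benzaldehyde | O=Cc1ccc(OCC=C)cc1Oc1cccc(O)c1 | intermediate
11 | 4‑(allyloxy)‑2‑(2‑bromo‑5‑hydroxyphenoxy)benzaldehyde | O=Cc1ccc(OCC=C)cc1Oc1cc(O)ccc1Br | intermediate
12 | 4‑(allyloxy)‑2‑[2‑bromo‑5‑hydroxy‑4‑(3‑methylbut‑2‑en‑1‑yl)phenoxy]benzaldehyde | O=Cc1ccc(OCC=C)cc1Oc1cc(O)c(CC=C(C)C)cc1Br | intermediate
13 | 4‑(allyloxy)‑2‑[5‑(allyloxy)‑2‑bromo‑4‑(3‑methylbut‑2‑en‑1‑yl)phenoxy]benzaldehyde | O=Cc1ccc(OCC=C)cc1Oc1cc(OCC=C)c(CC=C(C)C)cc1Br | intermediate
14 | {4‑(allyloxy)‑2‑[5‑(allyloxy)‑2‑bromo‑4‑(3‑methylbut‑2‑en‑1‑yl)phenoxy]phenyl}methanol | OCc1ccc(OCC=C)cc1Oc1cc(OCC=C)c(CC=C(C)C)cc1Br | intermediate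
15 | 1‑(allyloxy)‑5‑{5‑(allyloxy)‑2‑[(methylsulfanyl)methyl]phenoxy}‑4‑bromo‑2‑(3‑methylbut‑2‑en‑1‑yl)benzene | CSCc1ccc(OCC=C)cc1Oc1cc(OCC=C)c(CC=C(C)C)cc1Br | intermediate
16 | aryllithium from 15 (Li in place of Br on ring A) | CSCc1ccc(OCC=C)cc1Oc1cc(OCC=C)c(CC=C(C)C)cc1[Li] | intermediate
17 | cyclic hemiketal: oxolan‑2‑ol from addition of ring A to the lactone carbonyl of 6, aryl = 4‑(allyloxy)‑2‑{5‑(allyloxy)‑2‑[(methylsulfanyl)methyl]phenoxy}‑5‑(3‑methylbut‑2‑en‑1‑yl)phenyl, core (1R,2R,5S,7R), hemiketal carbon as anomeric mixture | CSCc1ccc(OCC=C)cc1Oc1cc(OCC=C)c(CC=C(C)C)cc1C1(O)[C@@H]2[C@H]3[C@H](CC[C@@]3(C)O1)C2(C)C | intermediate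
18 | dimethylsulfonium triflate of 17 (SMe of ring B methylated) | C[S+](C)Cc1ccc(OCC=C)cc1Oc1cc(OCC=C)c(CC=C(C)C)cc1C1(O)[C@@H]2[C@H]3[C@H](CC[C@@]3(C)O1)C2(C)C.[O-]S(=O)(=O)C(F)(F)F | intermediate
19 | 10,11‑epoxy‑10,11‑dihydrodibenzo[b,f]oxepine carrying at C‑11 the endo‑7‑yl group of (1R,2R,5S)‑2‑hydroxy‑2,6,6‑trimethylbicyclo[3.2.0]heptane (free tertiary alcohol, present as alkoxide), epoxide configuration not defined | C=CCOc1ccc2c(c1)Oc1cc(OCC=C)c(CC=C(C)C)cc1C1(OC21)[C@@H]1[C@H]2[C@H](CC[C@@]2(C)O)C1(C)C | intermediate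
20 | ring‑enlarged hydroxy oxane: C‑10 bonded to the oxane oxygen, C‑11 carrying OH, ring A and the cyclobutane carbon; O‑10 and OH‑11 trans, their configuration relative to the core not defined | CC(C)=CCc1cc2c(cc1OCC=C)Oc1cc(OCC=C)ccc1C1C2(O)[C@@H]2[C@H]3[C@H](CC[C@@]3(C)O1)C2(C)C | intermediate
21 | bis‑O‑allyl ether of the target (both phenols allylated) | CC(C)=CCc1cc2c(cc1OCC=C)Oc1cc(OCC=C)ccc1C1=C2[C@@H]2[C@H]3[C@H](CC[C@@]3(C)O1)C2(C)C | intermediate
22 | CNP0185814.1: dibenzo[b,f]oxepine‑fused cyclol, core stereocentres R (cyclobutane CH next to C‑11), R (ring‑fusion CH shared by three rings), S (second ring‑fusion CH), R (methyl‑bearing C–O carbon) | CC(C)=CCc1cc2c(cc1O)Oc1cc(O)ccc1C1=C2[C@@H]2[C@H]3[C@H](CC[C@@]3(C)O1)C2(C)C | target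

**Count and risks**

Total steps: 16. Longest linear sequence: 12 (steps 5 to 16); the core branch (steps 1 to 4) joins at step 12.

Steps most likely to fail:

Step 14. The alkoxide may fail to open the epoxide at the distal benzylic carbon (5‑exo attack at the tertiary carbon, or no cyclisation), or the ylide may be lost to Sommelet–Hauser rearrangement before it reaches the hindered ketone. Fallback, setting out from 18 and rejoining at 21: the ylide step is run with one equivalent of KOt‑Bu at −78 °C and quenched cold so that epoxide 19 is isolated as an ordinary Corey–Chaykovsky product. The epoxide is opened reductively with Cp2TiCl (from Cp2TiCl2 and Zn) and 1,4‑cyclohexadiene; the titanium‑bound oxygen stays on the less substituted C‑10 and the tertiary benzylic radical at C‑11 takes up hydrogen, giving diol F1. Dess–Martin oxidation of the secondary benzylic alcohol gives hydroxy ketone F2, and acid‑catalysed cyclodehydration of this δ‑hydroxy ketone (PPTS, toluene, 4 Å sieves) closes the oxane as enol ether 21, bypassing 20 and step 15.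

Step 3. The copper ion may fail to bind the trisubstituted olefin together with the hindered ring olefin, so that no cycloaddition takes place, or the tertiary allylic ether may ionise. Fallback, setting out from 1 and rejoining at 6: rhodium‑catalysed hydroformylation of the vinyl group of linalool (Rh(acac)(CO)2, PPh3, CO/H2, toluene, 60 °C), the linear aldehyde closing on the tertiary hydroxyl, gives lactol F3. Oxidation with Ag2CO3 on Celite gives γ‑lactone F4. α‑Selenenylation (LDA, PhSeBr, THF, −78 °C) gives selenide F5, and oxidation with NaIO4 followed by syn elimination gives butenolide F6. Acetone‑sensitised irradiation (300 nm) of F6, an intramolecular enone‑type [2+2] photocycloaddition of the 1,6‑diene, should give lactone 6 directly with the same forced cis fusions.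

Step 8. O‑alkylation may outcompete ortho C‑alkylation of the phenoxide, or attack may occur between the two oxygens. Fallback, setting out from 11 and rejoining at 12: copper‑catalysed O‑alkylation with 2‑methylbut‑3‑yn‑2‑yl methyl carbonate (CuCl2 cat., DBU, MeCN, 0 °C) gives propargyl ether F7. Semi‑hydrogenation (H2, Pd/CaCO3 poisoned with lead, quinoline) gives dimethylallyl ether F8, whose aromatic Claisen rearrangement (toluene, 110 °C) delivers the prenyl group to the free ortho position and returns phenol 12; the primary allyl ether on ring B needs much higher temperatures to rearrange.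

Further compounds
F1 | step 14 | 10‑hydroxy‑10,11‑dihydrodibenzo[b,f]oxepine with H and the hydroxy‑bicycloheptyl group at C‑11 (diol) | CC(C)=CCc1cc2c(cc1OCC=C)Oc1cc(OCC=C)ccc1C(O)C2[C@@H]1[C@H]2[C@H](CC[C@@]2(C)O)C1(C)C
F2 | step 14 | 11‑substituted dibenzo[b,f]oxepin‑10(11H)‑one with free tertiary alcohol (hydroxy ketone) | CC(C)=CCc1cc2c(cc1OCC=C)Oc1cc(OCC=C)ccc1C(=O)C2[C@@H]1[C@H]2[C@H](CC[C@@]2(C)O)C1(C)C
F3 | step 3 | (5R)‑5‑methyl‑5‑(4‑methylpent‑3‑en‑1‑yl)oxolan‑2‑ol | OC1CC[C@](C)(O1)CCC=C(C)C
F4 | step 3 | (5R)‑5‑methyl‑5‑(4‑methylpent‑3‑en‑1‑yl)oxolan‑2‑one | O=C1CC[C@](C)(O1)CCC=C(C)C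
F5 | step 3 | (5R)‑5‑methyl‑5‑(4‑methylpent‑3‑en‑1‑yl)‑3‑(phenylselanyl)oxolan‑2‑one | O=C1C([Se]c2ccccc2)C[C@](C)(O1)CCC=C(C)C
F6 | step 3 | (5R)‑5‑methyl‑5‑(4‑methylpent‑3‑en‑1‑yl)furan‑2(5H)‑one | O=C1C=C[C@](C)(O1)CCC=C(C)C
F7 | step 8 | 4‑(allyloxy)‑2‑{2‑bromo‑5‑[(2‑methylbut‑3‑yn‑2‑yl)oxy]phenoxy}benzaldehyde | O=Cc1ccc(OCC=C)cc1Oc1cc(OC(C)(C)C#C)ccc1Br
F8 | step 8 | 4‑(allyloxy)‑2‑{2‑bromo‑5‑[(2‑methylbut‑3‑en‑2‑yl)oxy]phenoxy}benzaldehyde | O=Cc1ccc(OCC=C)cc1Oc1cc(OC(C)(C)C=C)ccc1Br
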